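Numbering: C1 = ester carbonyl, C2 = CH2, C3 and C5 = the two oxygen-bearing carbons of the 1,2-dioxolane ring, C4 = ring CH2, C6 = CH2, C7 = CH(CH3), C8–C13 = (CH2)6, then phenyl.
Cuts, in order: C2–C3 (ring peroxycarbenium ion + ketene silyl acetal); O–C3 and O–C5 of the dioxolane ring (β-hydroperoxy ketone, whose C5–OOH comes from H2O2 and a temporary oxetane ring C3–C4–C5–O); C5–CH3 (methyl addition to a C5 ketone); last, C6–C7.
Enabling feature: ring carbon C5 bears oxygen and lies 1,3 to methine C7, and C8–C13 is a bare methylene chain that can hide a C8=C9 double bond. C5(=O)–C6–C7–C8=C9 is therefore the γ,δ-unsaturated-ketone retron of a Claisen rearrangement. Its allyl vinyl ether C6=C5–O–C9–C8=C7 arises from an alkyne (C5≡C6) and an allylic alcohol (C9–OH).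
Forward: the allylic alcohol (C7–C13, phenyl, C7-methyl) and the alkyne (C3–C6, C3-methyl) are made separately and joined in one flask (O–H addition, then [3,3] shift). Hydrogenation, C5 methylation, oxetane ring, perhydrolysis and dioxolane ring closure follow, and the acetate arm comes last.
Stereochemistry: C7 by 1,3-chirality transfer from the sacrificial C9 carbinol (Sharpless kinetic resolution). C5 by 1,3-relay from the sacrificial C3 carbinol of (S)-propylene oxide (chelate-controlled methyl addition, then inversion by H2O2). C3 last, by attack on the flat ring cation anti to the C5 side chain.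

Key step: step 5

Assumption: the 1,3-induction in step 7 is taken as syn, as the chelate model predicts; should it be anti, (R)-2-methyloxirane would be used in step 3 and nothing else changes.

Step 1
Reactants: 1 (4-bromobutyl)benzene; 2 (E)-but-2-enal
Product: 4 rac-(E)-8-phenyloct-2-en-4-ol, via 4-phenylbutylmagnesium bromide 3 (not isolated)
Conditions: Mg, THF, reflux; then 2, −78 to 0 °C; aq NH4Cl
Reagents that add atoms: none
Why: Grignard formation and 1,2-addition to an enal, which a hard organomagnesium reagent prefers over 1,4-addition, keeps the E alkene of 2 and gives the carbinol as a racemate.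

Step 2
Reactants: 4 rac-(E)-8-phenyloct-2-en-4-ol
Product: 5 (2E,4S)-8-phenyloct-2-en-4-ol
Conditions: Ti(OiPr)4 (10 mol %), D-(−)-diisopropyl tartrate (15 mol %), t-BuOOH (0.6 equiv), 4 Å MS, CH2Cl2, −20 °C
Reagents that add atoms: none
Why: In the Sharpless kinetic resolution with the D-(−)-tartrate the (R)-enantiomer of an (E)-alkenyl alkyl carbinol is epoxidised much faster, so past half conversion the (S)-alcohol should remain in high enantiomeric purity and is separated from the polar epoxy alcohol by chromatography.

Step 3
Reactants: 6 (S)-2-methyloxirane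
Product: 7 (2S)-pent-4-yn-2-ol
Conditions: LiC≡CH·H2NCH2CH2NH2, DMSO, 0 °C to rt
Reagents that add atoms: lithium acetylide–ethylenediamine complex, [Li+].[C-]#C.NCCN
Why: SN2 opening of a terminal epoxide by acetylide takes place at the unsubstituted carbon, so the stereocentre of the chiral-pool epoxide is untouched.

Step 4
Reactants: 7 (2S)-pent-4-yn-2-ol
Product: 8 {[(2S)-pent-4-yn-2-yloxy]methyl}benzene
Conditions: NaH, BnBr, Bu4NI (cat.), THF, 0 °C to rt
Reagents that add atoms: benzyl bromide, BrCc1ccccc1
Why: Williamson etherification masks the hydroxyl, which would otherwise add to its own alkyne in step 5, with a group that leaves in the same hydrogenation that saturates the chain.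

Step 5
Reactants: 5 (2E,4S)-8-phenyloct-2-en-4-ol; 8 {[(2S)-pent-4-yn-2-yloxy]methyl}benzene
Product: 10 (2S,6S,7E)-2-(benzyloxy)-6-methyl-12-phenyldodec-7-en-4-one, via allyl vinyl ether 9 (not isolated)
Conditions: [Au(IPr)(NTf2)] (2 mol %; IPr = 1,3-bis(2,6-diisopropylphenyl)imidazol-2-ylidene), 4 Å MS, toluene, 60 °C; then 120 °C, sealed tube
Reagents that add atoms: none
Why: Monovalent gold π-activates the terminal alkyne of 8, the carbinol O–H of 5 adds at the internal carbon C5 (Markovnikov), and protodeauration releases the 2-alkoxy-1-alkene 9, an allyl vinyl ether C6=C5–O–C9–C8=C7 whose ether oxygen is the temporary tether between the two halves. At 120 °C 9 undergoes a concerted, suprafacial [3,3]-sigmatropic (Claisen) shift through a chair transition state, which trades the C9–O bond for the C6–C7 bond and unveils the C5 ketone. The closest known reaction types are the tandem gold-catalysed alkyne hydroalkoxylation/Claisen rearrangement of allylic alcohols and the Saucy–Marbet ketone Claisen; no ring is closed. The one new stereocentre, C7, is controlled by the (S)-carbinol C9 together with the E geometry of C7=C8: the (CH2)4Ph group sits equatorial, because an axial position would clash 1,3-diaxially with the C4 substituent on C5, so C6 is delivered to the face of C7 from which oxygen departs at C9, giving (6S) in 10 (R after saturation) and an E C8=C9 alkene. The step needs Markovnikov regioselectivity (terminal alkyl alkyne), mono-addition instead of ketal formation (hindered secondary alcohol, equimolar partners, sieves against hydration), an allylic C–O bond that stays intact until the shift (acid-free and silver-free NHC–gold catalyst in a non-polar solvent) and an enol ether double bond that stays at C5=C6 instead of moving to C4=C5 (no Brønsted acid).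

Step 6
Reactants: 10 (2S,6S,7E)-2-(benzyloxy)-6-methyl-12-phenyldodec-7-en-4-one
Product: 11 (2S,6R)-2-hydroxy-6-methyl-12-phenyldodecan-4-one
Conditions: H2 (1 atm), Pt/C, EtOAc, rt; then Pd(OH)2/C added, H2 (1 atm), rt
Reagents that add atoms: none
Why: Catalytic hydrogenation removes two helpers in one operation, the C8=C9 alkene over platinum (less prone than palladium to move the double bond into the C7 stereocentre) and the benzyl ether by hydrogenolysis over palladium, while ketone and phenyl ring survive at 1 atm.

Step 7
Reactants: 11 (2S,6R)-2-hydroxy-6-methyl-12-phenyldodecan-4-one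
Product: 12 (2S,4R,6R)-4,6-dimethyl-12-phenyldodecane-2,4-diol
Conditions: TiCl4 (1.1 equiv), CH2Cl2, −78 °C; then MeCeCl2 (from MeLi and CeCl3, 3 equiv), THF, −78 °C; H2O
Reagents that add atoms: methyllithium, [Li]C
Why: In this chelation-controlled 1,2-addition the trichlorotitanium alkoxide of the C3 hydroxyl binds the C5 carbonyl in a six-membered half-chair with the C3 methyl equatorial, and the non-basic organocerium reagent attacks axially, which should give the 1,3-syn diol with (R)-C5 without retro-aldol cleavage, the anti diol being removable by chromatography.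

Step 8
Reactants: 12 (2S,4R,6R)-4,6-dimethyl-12-phenyldodecane-2,4-diol
Product: 14 (2R,4R)-2,4-dimethyl-2-[(2R)-2-methyl-8-phenyloctyl]oxetane, via secondary mesylate 13 (not isolated)
Conditions: MsCl (1.1 equiv), Et3N, CH2Cl2, −20 °C; then KOt-Bu, THF, 0 °C to rt
Reagents that add atoms: none
Why: Only the secondary hydroxyl is mesylated, and intramolecular Williamson etherification (4-exo-tet, inversion at the sacrificial C3, C5–O bond untouched) closes the temporary oxetane ring, low temperature being used to hold back Grob fragmentation.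

Step 9
Reactants: 14 (2R,4R)-2,4-dimethyl-2-[(2R)-2-methyl-8-phenyloctyl]oxetane
Product: 15 (2R,4S,6R)-4-hydroperoxy-4,6-dimethyl-12-phenyldodecan-2-ol
Conditions: H2O2 (anhydrous, in Et2O, 10 equiv), Me3SiOTf (0.2 equiv), Et2O, −78 to −20 °C
Reagents that add atoms: hydrogen peroxide, OO
Why: In the Lewis-acid-promoted perhydrolysis of a 2,2-disubstituted oxetane the strain-activated C5–O bond is attacked by H2O2 at the tertiary carbon from the rear in a borderline SN2 process, so the C5–OOH centre should form with inversion in the (S) configuration of the target.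

Step 10
Reactants: 15 (2R,4S,6R)-4-hydroperoxy-4,6-dimethyl-12-phenyldodecan-2-ol
Product: 16 (2R,4S,6R)-4,6-dimethyl-12-phenyl-4-[(triethylsilyl)peroxy]dodecan-2-ol
Conditions: Et3SiCl (1.05 equiv), imidazole, DMF, −20 °C
Reagents that add atoms: chlorotriethylsilane, CC[Si](Cl)(CC)CC
Why: The hydroperoxide O–H is more acidic and, through the alpha effect, more nucleophilic than the secondary alcohol, so one equivalent of chlorosilane should silylate it selectively and shield it from the oxidant of step 11.

Step 11
Reactants: 16 (2R,4S,6R)-4,6-dimethyl-12-phenyl-4-[(triethylsilyl)peroxy]dodecan-2-ol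
Product: 17 (4S,6R)-4,6-dimethyl-12-phenyl-4-[(triethylsilyl)peroxy]dodecan-2-one
Conditions: Dess–Martin periodinane, CH2Cl2, 0 °C to rt
Reagents that add atoms: none
Why: Dess–Martin oxidation of the secondary alcohol erases the sacrificial C3 stereocentre under near-neutral conditions that a fully substituted silyl peroxide tolerates.

Step 12
Reactants: 17 (4S,6R)-4,6-dimethyl-12-phenyl-4-[(triethylsilyl)peroxy]dodecan-2-one
Product: 19 (5S)-3-methoxy-3,5-dimethyl-5-[(2R)-2-methyl-8-phenyloctyl]-1,2-dioxolane (both C3 epimers), via peroxyhemiketal 18 (not isolated)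
Conditions: p-TsOH·H2O (10 mol %), MeOH, 4 Å MS, rt
Reagents that add atoms: methanol, CO
Why: Acid methanolysis removes the silyl group, the freed hydroperoxide adds to the C3 ketone (5-exo-trig) to close the dioxolane ring as peroxyhemiketal 18, and acid-catalysed ketal exchange gives 19, whose C3 configuration is of no consequence.

Step 13
Reactants: 19 (5S)-3-methoxy-3,5-dimethyl-5-[(2R)-2-methyl-8-phenyloctyl]-1,2-dioxolane; 20 1-(tert-butyldimethylsilyloxy)-1-methoxyethene
Product: 22 methyl 2-{(3R,5S)-3,5-dimethyl-5-[(2R)-2-methyl-8-phenyloctyl]-1,2-dioxolan-3-yl}acetate, via peroxycarbenium ion 21 (not isolated)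
Conditions: TiCl4 (1.2 equiv), 20 (3 equiv), CH2Cl2, −78 °C; H2O
Reagents that add atoms: none
Why: Lewis-acid ionisation of the peroxyketal to the planar ion 21 and Mukaiyama-type capture by the ketene silyl acetal is a displacement known for 3-alkoxy-1,2-dioxolanes, in which the nucleophile should approach C3 on the ring face anti to the long C5 side chain (syn to the C5 methyl) and so set (3R) with the two large arms trans, the cis isomer being removed by chromatography.

Compound list
1 | (4-bromobutyl)benzene | BrCCCCc1ccccc1 | starting material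
2 | (E)-but-2-enal | C/C=C/C=O | starting material
3 | 4-phenylbutylmagnesium bromide | Br[Mg]CCCCc1ccccc1 | intermediate
4 | rac-(E)-8-phenyloct-2-en-4-ol | C/C=C/C(O)CCCCc1ccccc1 | intermediate
5 | (2E,4S)-8-phenyloct-2-en-4-ol | C/C=C/[C@@H](O)CCCCc1ccccc1 | intermediate
6 | (S)-2-methyloxirane | C[C@H]1CO1 | starting material
7 | (2S)-pent-4-yn-2-ol | C[C@H](O)CC#C | intermediate
8 | {[(2S)-pent-4-yn-2-yloxy]methyl}benzene | C[C@H](OCc1ccccc1)CC#C | intermediate
9 | (4S)-4-(benzyloxy)-2-{[(2E,4S)-8-phenyloct-2-en-4-yl]oxy}pent-1-ene | C[C@H](OCc1ccccc1)CC(=C)O[C@H](/C=C/C)CCCCc1ccccc1 | intermediate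
10 | (2S,6S,7E)-2-(benzyloxy)-6-methyl-12-phenyldodec-7-en-4-one | C[C@H](OCc1ccccc1)CC(=O)C[C@H](C)/C=C/CCCCc1ccccc1 | intermediate
11 | (2S,6R)-2-hydroxy-6-methyl-12-phenyldodecan-4-one | C[C@H](O)CC(=O)C[C@H](C)CCCCCCc1ccccc1 | intermediate
12 | (2S,4R,6R)-4,6-dimethyl-12-phenyldodecane-2,4-diol | C[C@H](O)C[C@@](C)(C[C@H](C)CCCCCCc1ccccc1)O | intermediate
13 | (2S,4R,6R)-4-hydroxy-4,6-dimethyl-12-phenyldodecan-2-yl methanesulfonate | C[C@H](OS(C)(=O)=O)C[C@@](C)(C[C@H](C)CCCCCCc1ccccc1)O | intermediate
14 | (2R,4R)-2,4-dimethyl-2-[(2R)-2-methyl-8-phenyloctyl]oxetane | C[C@@H]1C[C@@](C)(C[C@H](C)CCCCCCc2ccccc2)O1 | intermediate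
15 | (2R,4S,6R)-4-hydroperoxy-4,6-dimethyl-12-phenyldodecan-2-ol | C[C@@H](O)C[C@](C)(C[C@H](C)CCCCCCc1ccccc1)OO | intermediate
16 | (2R,4S,6R)-4,6-dimethyl-12-phenyl-4-[(triethylsilyl)peroxy]dodecan-2-ol | C[C@@H](O)C[C@](C)(C[C@H](C)CCCCCCc1ccccc1)OO[Si](CC)(CC)CC | intermediate
17 | (4S,6R)-4,6-dimethyl-12-phenyl-4-[(triethylsilyl)peroxy]dodecan-2-one | CC(=O)C[C@](C)(C[C@H](C)CCCCCCc1ccccc1)OO[Si](CC)(CC)CC | intermediate
18 | (5S)-3,5-dimethyl-5-[(2R)-2-methyl-8-phenyloctyl]-1,2-dioxolan-3-ol (both C3 epimers) | CC1(O)C[C@](C)(C[C@H](C)CCCCCCc2ccccc2)OO1 | intermediate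
19 | (5S)-3-methoxy-3,5-dimethyl-5-[(2R)-2-methyl-8-phenyloctyl]-1,2-dioxolane (both C3 epimers) | COC1(C)C[C@](C)(C[C@H](C)CCCCCCc2ccccc2)OO1 | intermediate
20 | 1-(tert-butyldimethylsilyloxy)-1-methoxyethene | C=C(OC)O[Si](C)(C)C(C)(C)C | starting material
21 | (5S)-3,5-dimethyl-5-[(2R)-2-methyl-8-phenyloctyl]-1,2-dioxolan-3-ylium (peroxycarbenium ion) | CC1=[O+]O[C@@](C)(C[C@H](C)CCCCCCc2ccccc2)C1 | intermediate
22 | methyl 2-{(3R,5S)-3,5-dimethyl-5-[(2R)-2-methyl-8-phenyloctyl]-1,2-dioxolan-3-yl}acetate | COC(=O)C[C@@]1(C)C[C@](C)(C[C@H](C)CCCCCCc2ccccc2)OO1 | target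

Total step count: 13. Longest linear sequence: 11 steps (1, 2, 5–13; the branch 3, 4, 5–13 is equally long).

Steps most likely to fail

Step 5. The allylic alcohol may ionise or undergo SN2′ etherification at gold, which would erode the chirality transfer. The alkyne may also take up a second alcohol or water. The fallback sets out from 8 and 5 and comes back at 10. It forms the C5–O bond under basic, non-ionising conditions by copper-catalysed vinylation instead of π-acid catalysis. α-Selective hydroalumination of 8 (DIBAL-H, Ni(dppp)Cl2 cat., THF) followed by N-iodosuccinimide gives (4S)-4-(benzyloxy)-2-iodopent-1-ene F1. The domino C–O coupling/Claisen rearrangement of this vinyl iodide with 5 (CuI cat., 3,4,7,8-tetramethyl-1,10-phenanthroline, Cs2CO3, o-xylene, 120 °C) passes through the same allyl vinyl ether 9 and delivers 10.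

Step 9. The activated oxetane may ionise fully to a free tertiary cation, with loss of stereochemical integrity at C5 or elimination. The product hydroperoxide may also attack a second oxetane. The fallback sets out from 11 and comes back at 17, and so also bypasses steps 7, 8 and 10. It makes the C5–O bond by a radical instead of an ionic process and relies on separation of diastereomers. Petasis methylenation of 11 (Cp2TiMe2, toluene, 70 °C) gives (2S,6R)-6-methyl-4-methylidene-12-phenyldodecan-2-ol F2. Mukaiyama–Isayama hydroperoxysilylation (Co(thd)2 cat., O2, Et3SiH, 1,2-dichloroethane, rt) places hydrogen on the methylene carbon and the silylperoxy group on C5 without facial control. It gives (2S,4S,6R)-4,6-dimethyl-12-phenyl-4-[(triethylsilyl)peroxy]dodecan-2-ol F3 together with (2S,4R,6R)-4,6-dimethyl-12-phenyl-4-[(triethylsilyl)peroxy]dodecan-2-ol F4. The neighbouring carbinol centre should allow their separation by chromatography. Dess–Martin oxidation of the (4S) isomer then gives 17.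

Step 13. Facial selectivity at the flat cation may be poor, or the Lewis acid may induce heterolysis of the O–O bond with skeletal fragmentation. The fallback sets out from 17 and comes back at 22. It closes the ring by forming the O–C3 bond last instead of the C2–C3 bond. Horner–Wadsworth–Emmons olefination of 17 (trimethyl phosphonoacetate, NaH, THF) gives methyl (2E,5S,7R)-3,5,7-trimethyl-13-phenyl-5-[(triethylsilyl)peroxy]tridec-2-enoate F5. Desilylation (Et3N·3HF, THF) gives methyl (2E,5S,7R)-5-hydroperoxy-3,5,7-trimethyl-13-phenyltridec-2-enoate F6. Base-induced intramolecular oxa-Michael addition (Et2NH, CF3CH2OH, 5-exo-trig) closes the dioxolane ring to 22, which is separated from its C3 epimer by chromatography.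

Further compounds
F1 | step 5 | (4S)-4-(benzyloxy)-2-iodopent-1-ene | C[C@H](OCc1ccccc1)CC(I)=C
F2 | step 9 | (2S,6R)-6-methyl-4-methylidene-12-phenyldodecan-2-ol | C[C@H](O)CC(=C)C[C@H](C)CCCCCCc1ccccc1
F3 | step 9 | (2S,4S,6R)-4,6-dimethyl-12-phenyl-4-[(triethylsilyl)peroxy]dodecan-2-ol | C[C@H](O)C[C@](C)(C[C@H](C)CCCCCCc1ccccc1)OO[Si](CC)(CC)CC
F4 | step 9 | (2S,4R,6R)-4,6-dimethyl-12-phenyl-4-[(triethylsilyl)peroxy]dodecan-2-ol | C[C@H](O)C[C@@](C)(C[C@H](C)CCCCCCc1ccccc1)OO[Si](CC)(CC)CC
F5 | step 13 | methyl (2E,5S,7R)-3,5,7-trimethyl-13-phenyl-5-[(triethylsilyl)peroxy]tridec-2-enoate | COC(=O)/C=C(\C)C[C@](C)(C[C@H](C)CCCCCCc1ccccc1)OO[Si](CC)(CC)CC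
F6 | step 13 | methyl (2E,5S,7R)-5-hydroperoxy-3,5,7-trimethyl-13-phenyltridec-2-enoate | COC(=O)/C=C(\C)C[C@](C)(C[C@H](C)CCCCCCc1ccccc1)OO
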